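The pitfall in this flask is to read the chain length straight off the ratio of two constants. Pre-initiator gives initiator, initiator takes a free monomer and becomes a living end, and the living end then either adds free monomer to its chain or meets a free monomer and becomes a dead end.

    pre-initiator → initiator (k1 = 0.0117 min⁻¹)
    free monomer + initiator → living end + monomer in chains (k2 = 0.367 L mol⁻¹ min⁻¹)
    living end + free monomer → dead end (k3 = 0.0395 L mol⁻¹ min⁻¹)
    free monomer + living end → monomer in chains + living end, rate k4*[living end]*[free monomer] (k4 = 0.370 L mol⁻¹ min⁻¹)

| flask | free monomer | pre-initiator | time |
|---|---|---|---|
| spring | 0.60 M | 10 mol% | 40 min |
| midnight | 0.60 M | 10 mol% | 80 min |

- which of the two ends with the longer chains by the average number of monomer units in a chain (chains begun, living or dead) ("neither" if they lie within 10%) (spring / midnight / neither)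
- average number of monomer units in a chain (chains begun, living or dead) at the end, spring
- average number of monomer units in a chain (chains begun, living or dead) at the end, midnight

- the average divides the monomer in chains by the number of chains begun, living and dead together
- run time (spring): 40 min

Turnovers can be counted. Both fates of a living end go with free monomer, so the odds stay at 9.37 additions per death, and a finished chain holds on average 10.4 units, the first one counted (the kinetic chain length). With free monomer at its whole charge, a living end adds a unit every 4.50 min, so the 40 min of spring hold 8.89 additions. Both figures speak for long chains in spring, yet a third figure does not go with them. Pre-initiator has a half-life of 59 min, longer than the run of spring, so 62.6% of it remains at the end of spring and chains are still being begun then.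

The average therefore covers chains of mixed ages. A living end lives on average 42.2 min at the whole charge, so the run of spring lasts 0.948 such lives and that of midnight 1.90. Call that count x. With chains begun evenly through the run and free monomer held at its charge, spring comes to 4.32 units and midnight to 6.17. This mixed-age length is one unit plus the odds times the quantity: one, less (one less e to the minus x) over x. The mixed-age length of spring stands below the finished length, and that of midnight is longer than that of spring by a factor of 1.43, so this reckoning chooses midnight.

The forecast gives midnight, with 4 for spring and 5.8 for midnight, holding that “monomer in chains grows faster than chains begun”.

The simulation gives midnight, with 4.04 for spring and 5.77 for midnight. The mixed-age lengths of 4.32 and 6.17 stand above these, and free monomer stood at 85% of its charge at the end of spring and 64% at the end of midnight. Read at 2.5 h, spring has a mixed-age length of 7.81, and its simulated average there is 7.14, with 38% of the free monomer left.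

(Its constants were chosen freely; no experiment stands behind them.)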